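The target is (S)-naringenin trimethyl ether with two further methoxy groups, so the plan disconnects the C6–OMe and C8–OMe bonds of ring A and takes C2 from the chiral pool. One copper-catalysed operation exchanges both bromines of a 6,8-dibromide for methoxide. It exploits the fact that C6 and C8 of ring A each sit between two oxygen-bearing carbons (C5/C7 and C7/C8a) and para to a third, so NBS places the halogens exactly there and ring B stays untouched. In the precursor the C4 carbonyl is masked as a cis-4-silyloxy group; hot methoxide then finds no enolisable ketone and cannot open ring C at C2.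

Key step: step 5

Remarks and assumptions
- Diazomethane is assumed to be used as an ethereal solution freshly generated from commercial N-methyl-N-nitroso-p-toluenesulfonamide and KOH; this reagent preparation is not counted as a step.
- Stereodescriptors were checked against the structures: with C2 = S, the 2,4-cis carbinol and its ethers are (2S,4S). C4 is a temporary stereocentre that is erased in step 7, so either C4 epimer would converge on the target.
- Steps 4 and 5 are twofold substitutions. The mono-substituted intermediates listed (9, 12) are those expected to form first, C8 being the less hindered site; the regioisomeric mono-substituted species would converge on the same products.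

Step 1
Reactants: 1 (S)-naringenin; 2 diazomethane
Product: 4 (2S)-5,7-dimethoxy-2-(4-methoxyphenyl)chroman-4-one, via (S)-naringenin 7,4'-dimethyl ether 3 (not isolated)
Conditions: CH2N2 (large excess, in portions), Et2O/MeOH, 0 °C → rt, dark, 2–3 d
Reagents that add atoms: diazomethane, C=[N+]=[N-]
Why: Phenol O-methylation by diazomethane (proton transfer, then SN2 on the methyldiazonium ion) needs no base, so neither enolate-driven retro-oxa-Michael opening of ring C nor 4'-phenoxide-assisted C2–O1 cleavage can scramble C2; the hydrogen-bonded 5-OH reacts last and is the reason for the excess, the methanol co-solvent and the long reaction time.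

Step 2
Reactants: 4 (2S)-5,7-dimethoxy-2-(4-methoxyphenyl)chroman-4-one
Product: 5 (2S,4S)-5,7-dimethoxy-2-(4-methoxyphenyl)chroman-4-ol (2,4-cis)
Conditions: NaBH4, THF/EtOH, 0 °C → rt; acetone quench, neutral aqueous work-up
Reagents that add atoms: none
Why: Borohydride 1,2-reduction of the aryl ketone, in which hydride adds pseudo-axially to C4 on the face opposite the equatorial C2 aryl group (substrate control) and should give the 2,4-cis carbinol (4S); no acid is used because the trioxygenated benzylic alcohol ionises easily.

Step 3
Reactants: 5 (2S,4S)-5,7-dimethoxy-2-(4-methoxyphenyl)chroman-4-ol; 6 tert-butyldimethylsilyl chloride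
Product: 7 (2S,4S)-4-(tert-butyldimethylsilyloxy)-5,7-dimethoxy-2-(4-methoxyphenyl)chromane
Conditions: TBSCl, imidazole, DMAP (cat.), DMF, rt
Reagents that add atoms: tert-butyldimethylsilyl chloride, CC(C)(C)[Si](C)(C)Cl
Why: Imidazole-promoted O-silylation (via the N-silylimidazolium ion) is free of Lewis and Brønsted acid, so the ionisation-prone benzylic carbinol should be capped without loss of water and without touching either stereocentre.

Step 4
Reactants: 7 (2S,4S)-4-(tert-butyldimethylsilyloxy)-5,7-dimethoxy-2-(4-methoxyphenyl)chromane; 8 N-bromosuccinimide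
Product: 10 (2S,4S)-6,8-dibromo-4-(tert-butyldimethylsilyloxy)-5,7-dimethoxy-2-(4-methoxyphenyl)chromane, via 8-bromo monobromide 9 (not isolated)
Conditions: NBS (2.05 equiv), NaHCO3 (solid), MeCN, 0 °C, dark
Reagents that add atoms: N-bromosuccinimide, O=C1CCC(=O)N1Br
Why: Electrophilic aromatic bromination (SEAr) should go to C6 and C8, each ortho to two and para to one ring-A oxygen and therefore far more reactive than C3'/C5' of ring B with a single ortho oxygen; cold, dark, buffered conditions and exactly two equivalents guard against benzylic radical bromination, ipso attack and acid-induced ionisation at C4.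

Step 5
Reactants: 10 (2S,4S)-6,8-dibromo-4-(tert-butyldimethylsilyloxy)-5,7-dimethoxy-2-(4-methoxyphenyl)chromane; 11 sodium methoxide
Product: 13 (2S,4S)-4-(tert-butyldimethylsilyloxy)-5,6,7,8-tetramethoxy-2-(4-methoxyphenyl)chromane, via 6-bromo-8-methoxy monoether 12 (not isolated)
Conditions: CuBr (0.5 equiv), NaOMe (25 wt% in MeOH, 12 equiv), DMF, 100 °C, degassed, Ar, sealed tube
Reagents that add atoms: sodium methoxide, [Na+].[O-]C
Why: Methoxide and CuBr form a copper(I) methoxide/dimethoxycuprate that adds oxidatively to each C–Br bond and releases the aryl methyl ether by reductive elimination from copper(III), returning Cu(I) to the cycle. The closest known reaction is the Ullmann-type copper-catalysed methoxylation of polybrominated, polyoxygenated arenes (bromophenols, bromoanisoles, brominated flavonoid ethers) with NaOMe/CuBr in DMF–MeOH. No ring is closed and no stereocentre is created; the step forms the two C(sp2)–O bonds at C6 and C8. Regiochemistry is fixed by the bromines, because neither C–Br carbon has an ortho hydrogen, so an aryne pathway is impossible and substitution is strictly ipso. The selectivity required is substitution over hydrodebromination at two doubly ortho-flanked carbons, which is served by a large excess of concentrated methoxide, the small nucleophile, and rigorous exclusion of oxygen and water. C2 keeps its configuration because C4 is an sp3 silyl ether, so there is no carbonyl, no C3 enolate and no E1cB opening of ring C to a chalcone, while the aryl methyl ethers are inert to methoxide.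

Step 6
Reactants: 13 (2S,4S)-4-(tert-butyldimethylsilyloxy)-5,6,7,8-tetramethoxy-2-(4-methoxyphenyl)chromane
Product: 14 (2S,4S)-5,6,7,8-tetramethoxy-2-(4-methoxyphenyl)chroman-4-ol
Conditions: TBAF (1 M in THF, 2 equiv), THF, 0 °C → rt; water quench
Reagents that add atoms: none
Why: Fluoride-mediated desilylation (attack at silicon, driven by the Si–F bond) is non-acidic, so the highly ionisable pentaoxygenated benzylic C4–O bond and both stereocentres should stay intact.

Step 7
Reactants: 14 (2S,4S)-5,6,7,8-tetramethoxy-2-(4-methoxyphenyl)chroman-4-ol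
Product: 15 (2S)-5,6,7,8-tetramethoxy-2-(4-methoxyphenyl)chroman-4-one [(2S)-5,6,7,8,4'-pentamethoxyflavanone]
Conditions: Dess–Martin periodinane (1.3 equiv), NaHCO3 (5 equiv), CH2Cl2, 0 °C → rt; Na2S2O3/NaHCO3 work-up
Reagents that add atoms: none
Why: Dess–Martin oxidation (ligand exchange at iodine(V), then intramolecular α-deprotonation by acetate) should convert the secondary benzylic alcohol into the ketone under bicarbonate-buffered conditions, so the carbinol does not ionise and the flavanone is never exposed to base that could open ring C; C4 becomes sp2 and C2 stays S.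

Compound list
1 | (S)-naringenin, (2S)-5,7-dihydroxy-2-(4-hydroxyphenyl)chroman-4-one | Oc1ccc([C@@H]2CC(=O)c3c(O)cc(O)cc3O2)cc1 | starting material
2 | diazomethane | C=[N+]=[N-] | starting material
3 | (2S)-5-hydroxy-7-methoxy-2-(4-methoxyphenyl)chroman-4-one, (S)-naringenin 7,4'-dimethyl ether | COc1ccc([C@@H]2CC(=O)c3c(O)cc(OC)cc3O2)cc1 | intermediate
4 | (2S)-5,7-dimethoxy-2-(4-methoxyphenyl)chroman-4-one | COc1ccc([C@@H]2CC(=O)c3c(OC)cc(OC)cc3O2)cc1 | intermediate
5 | (2S,4S)-5,7-dimethoxy-2-(4-methoxyphenyl)chroman-4-ol (2,4-cis) | COc1ccc([C@@H]2C[C@H](O)c3c(OC)cc(OC)cc3O2)cc1 | intermediate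
6 | tert-butyldimethylsilyl chloride | CC(C)(C)[Si](C)(C)Cl | starting material
7 | (2S,4S)-4-(tert-butyldimethylsilyloxy)-5,7-dimethoxy-2-(4-methoxyphenyl)chromane | COc1ccc([C@@H]2C[C@H](O[Si](C)(C)C(C)(C)C)c3c(OC)cc(OC)cc3O2)cc1 | intermediate
8 | N-bromosuccinimide | O=C1CCC(=O)N1Br | starting material
9 | (2S,4S)-8-bromo-4-(tert-butyldimethylsilyloxy)-5,7-dimethoxy-2-(4-methoxyphenyl)chromane | COc1ccc([C@@H]2C[C@H](O[Si](C)(C)C(C)(C)C)c3c(OC)cc(OC)c(Br)c3O2)cc1 | intermediate
10 | (2S,4S)-6,8-dibromo-4-(tert-butyldimethylsilyloxy)-5,7-dimethoxy-2-(4-methoxyphenyl)chromane | COc1ccc([C@@H]2C[C@H](O[Si](C)(C)C(C)(C)C)c3c(OC)c(Br)c(OC)c(Br)c3O2)cc1 | intermediate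
11 | sodium methoxide | [Na+].[O-]C | starting material
12 | (2S,4S)-6-bromo-4-(tert-butyldimethylsilyloxy)-5,7,8-trimethoxy-2-(4-methoxyphenyl)chromane | COc1ccc([C@@H]2C[C@H](O[Si](C)(C)C(C)(C)C)c3c(OC)c(Br)c(OC)c(OC)c3O2)cc1 | intermediate
13 | (2S,4S)-4-(tert-butyldimethylsilyloxy)-5,6,7,8-tetramethoxy-2-(4-methoxyphenyl)chromane | COc1ccc([C@@H]2C[C@H](O[Si](C)(C)C(C)(C)C)c3c(OC)c(OC)c(OC)c(OC)c3O2)cc1 | intermediate
14 | (2S,4S)-5,6,7,8-tetramethoxy-2-(4-methoxyphenyl)chroman-4-ol | COc1ccc([C@@H]2C[C@H](O)c3c(OC)c(OC)c(OC)c(OC)c3O2)cc1 | intermediate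
15 | (2S)-5,6,7,8-tetramethoxy-2-(4-methoxyphenyl)chroman-4-one, (2S)-5,6,7,8,4'-pentamethoxyflavanone | COc1ccc([C@@H]2CC(=O)c3c(OC)c(OC)c(OC)c(OC)c3O2)cc1 | target

Total step count: 7
Longest linear sequence: 7 steps (1 → 15)

Steps most likely to fail

Step 5. The substitution may lose to reductive removal of bromine (a copper hydride formed by β-hydride elimination from copper methoxide), or may stall after the first exchange at the doubly flanked carbons. Attack of methoxide on silicon is a secondary concern. The fallback sets out from 10 and returns at 13. Dibromide 10 would undergo twofold bromine–lithium exchange with t-BuLi (4.2 equiv) in THF at −78 °C. The dilithio species would be quenched with trimethyl borate and hydrolysed to [(2S,4S)-4-(tert-butyldimethylsilyloxy)-5,7-dimethoxy-2-(4-methoxyphenyl)chromane-6,8-diyl]diboronic acid F1. Oxidation with H2O2/aqueous NaOH at 0 °C (1,2-aryl shift from boron to oxygen) should give (2S,4S)-4-(tert-butyldimethylsilyloxy)-5,7-dimethoxy-2-(4-methoxyphenyl)chromane-6,8-diol F2, handled under argon. Williamson methylation of both phenols (MeI, K2CO3, acetone, rt) would then deliver 13; no ketone is present while base is used, so C2 is not at risk.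

Step 1. The methylation may stall at the hydrogen-bonded 5-hydroxyl, so that dimethyl ether 3 accumulates, or diazomethane may begin to attack elsewhere on forcing. The fallback sets out from 1 and returns at 5. A short diazomethane treatment would be stopped at 3, which is then isolated. Reduction of 3 with NaBH4 (THF/EtOH) should give (2S,4S)-7-methoxy-2-(4-methoxyphenyl)chromane-4,5-diol F3, in which the phenol has lost its carbonyl hydrogen-bond partner. MeI/K2CO3 in acetone at rt would then methylate only the phenol and give 5. Base meets the molecule only after the ketone is gone, so ring C cannot open.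

Step 4. The very electron-rich ring A of silyl ether 7 may be over-oxidised or attacked ipso at C4a, traces of HBr may ionise the benzylic silyl ether, or the second bromination may lag. The fallback sets out from 4 and returns at 10. Bromination would be moved to the ketone stage: NBS (2.1 equiv) in DMF at rt should give (2S)-6,8-dibromo-5,7-dimethoxy-2-(4-methoxyphenyl)chroman-4-one F4, since C6 and C8 still carry three ortho/para oxygen donors and no labile benzylic ether is present. NaBH4 reduction would give the cis carbinol (2S,4S)-6,8-dibromo-5,7-dimethoxy-2-(4-methoxyphenyl)chroman-4-ol F5, and silylation (TBSCl, imidazole, DMF) would reach 10.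

Further compounds
F1 | step 5 | [(2S,4S)-4-(tert-butyldimethylsilyloxy)-5,7-dimethoxy-2-(4-methoxyphenyl)chromane-6,8-diyl]diboronic acid | COc1ccc([C@@H]2C[C@H](O[Si](C)(C)C(C)(C)C)c3c(OC)c(B(O)O)c(OC)c(B(O)O)c3O2)cc1
F2 | step 5 | (2S,4S)-4-(tert-butyldimethylsilyloxy)-5,7-dimethoxy-2-(4-methoxyphenyl)chromane-6,8-diol | COc1ccc([C@@H]2C[C@H](O[Si](C)(C)C(C)(C)C)c3c(OC)c(O)c(OC)c(O)c3O2)cc1
F3 | step 1 | (2S,4S)-7-methoxy-2-(4-methoxyphenyl)chromane-4,5-diol | COc1ccc([C@@H]2C[C@H](O)c3c(O)cc(OC)cc3O2)cc1
F4 | step 4 | (2S)-6,8-dibromo-5,7-dimethoxy-2-(4-methoxyphenyl)chroman-4-one | COc1ccc([C@@H]2CC(=O)c3c(OC)c(Br)c(OC)c(Br)c3O2)cc1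
F5 | step 4 | (2S,4S)-6,8-dibromo-5,7-dimethoxy-2-(4-methoxyphenyl)chroman-4-ol | COc1ccc([C@@H]2C[C@H](O)c3c(OC)c(Br)c(OC)c(Br)c3O2)cc1
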